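**Retrosynthetic overview**

1. The target 15 comes from benzyl ether 14 by hydrogenolysis; 14 comes from its isomer 12 by acid-mediated opening of ring C at O1–C2 and reclosure through the former 5-oxygen (Wessely–Moser isomerisation).
2. Feature used: ring A carries oxygen on C5, C6, C7, C8 and C8a, so C4a has two ortho oxygens (the one on C5 and O1 on C8a). Exchanging their roles turns a 5,8-dihydroxy-6,7-dimethoxy ring into the 5,6-dihydroxy-7,8-dimethoxy ring.
3. Compound 12 comes from 5-hydroxyflavone 10 by Elbs oxidation at C8; 10 comes from 5,6,7-trimethoxyflavone 9 by chelation-guided 5-O-demethylation.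
4. Flavone 9 comes from 1,3-diketone 8 by cyclodehydration; 8 comes from acetophenone 3 (from 3,4,5-trimethoxyphenol 1) and acid chloride 7 (from 2-hydroxy-6-methoxybenzoic acid 4) by a one-flask Baker–Venkataraman aroylation.
5. Ring order: rings A and B are bought; ring C is first closed in step 6, then opened and re-formed the other way round in step 9.

Key step: step 9

Assumption: the acid equilibrium between the two closures of ring C is taken to lie on the side of the 5,6-dihydroxy-7,8-dimethoxy isomer, by analogy with simpler 5,8-dihydroxy- and 5,7,8-trioxygenated flavones.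

**Route**

Step 1
Reactants: 1 3,4,5-trimethoxyphenol
Product: 3 1-(6-hydroxy-2,3,4-trimethoxyphenyl)ethanone, via difluoroboron chelate 2 (not isolated)
Conditions: AcOH, BF3·OEt2 (3 equiv), 90 °C; then H2O, 50 °C
Reagents that add atoms: acetic acid, CC(=O)O
Why: BF3-mediated Friedel–Crafts C-acetylation (Fries-type) ortho to the phenol at one of the two equivalent free positions; the ketone should form as its BF2 chelate, which water hydrolyses.

Step 2
Reactants: 4 2-hydroxy-6-methoxybenzoic acid
Product: 5 benzyl 2-(benzyloxy)-6-methoxybenzoate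
Conditions: BnBr (2.5 equiv), K2CO3, DMF, 60 °C
Reagents that add atoms: benzyl bromide, BrCc1ccccc1
Why: Williamson O-benzylation of the phenol together with SN2 alkylation of the carboxylate; warming overcomes the hydrogen bond of the salicylate hydroxyl.

Step 3
Reactants: 5 benzyl 2-(benzyloxy)-6-methoxybenzoate
Product: 6 2-(benzyloxy)-6-methoxybenzoic acid
Conditions: KOH, MeOH/H2O, reflux; then aq. HCl
Reagents that add atoms: potassium hydroxide, [K+].[OH-]
Why: Saponification of the benzyl ester; the two ortho alkoxy groups slow it, hence reflux, and the aryl ethers are inert to hydroxide.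

Step 4
Reactants: 6 2-(benzyloxy)-6-methoxybenzoic acid
Product: 7 2-(benzyloxy)-6-methoxybenzoyl chloride
Conditions: (COCl)2, DMF (cat.), CH2Cl2, 0 °C to rt; evaporation
Reagents that add atoms: oxalyl chloride, O=C(Cl)C(=O)Cl
Why: Acid chloride formation through the Vilsmeier-type chloroiminium species at room temperature, mild enough to leave the ortho benzyl ether untouched.

Step 5
Reactants: 3 1-(6-hydroxy-2,3,4-trimethoxyphenyl)ethanone; 7 2-(benzyloxy)-6-methoxybenzoyl chloride
Product: 8 1-(2-benzyloxy-6-methoxyphenyl)-3-(6-hydroxy-2,3,4-trimethoxyphenyl)propane-1,3-dione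
Conditions: LiN(SiMe3)2 (3.2 equiv), THF, −78 to −10 °C; then 7, −78 °C to rt; cold dilute HCl
Reagents that add atoms: none
Why: One-flask Baker–Venkataraman synthesis, in which the phenoxide–enolate dianion of 3 undergoes Claisen-type C-aroylation; any O-aroyl ester formed first should be carried to the same diketone by base-induced O-to-C acyl transfer, and the third equivalent of base holds the product as its enolate.

Step 6
Reactants: 8 1-(2-benzyloxy-6-methoxyphenyl)-3-(6-hydroxy-2,3,4-trimethoxyphenyl)propane-1,3-dione
Product: 9 2-(2-benzyloxy-6-methoxyphenyl)-5,6,7-trimethoxychromen-4-one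
Conditions: TsOH·H2O (cat.), toluene, reflux, Dean–Stark
Reagents that add atoms: none
Why: Acid-catalysed cyclodehydration of the o-hydroxyaryl 1,3-diketone (6-exo-trig addition of the only free phenol to the ring-B ketone, then loss of water) closes ring C as a single flavone.

Step 7
Reactants: 9 2-(2-benzyloxy-6-methoxyphenyl)-5,6,7-trimethoxychromen-4-one
Product: 10 2-(2-benzyloxy-6-methoxyphenyl)-5-hydroxy-6,7-dimethoxychromen-4-one
Conditions: MgBr2·OEt2 (3 equiv), MeCN, 80 °C; 1 M HCl work-up
Reagents that add atoms: none
Why: Chelation-controlled ether cleavage, in which magnesium bound between the C4 carbonyl oxygen and the peri 5-methoxy oxygen activates only that methyl toward SN2 attack by bromide; the other methyl ethers and the benzyl ether cannot form this six-membered chelate.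

Step 8
Reactants: 10 2-(2-benzyloxy-6-methoxyphenyl)-5-hydroxy-6,7-dimethoxychromen-4-one
Product: 12 2-(2-benzyloxy-6-methoxyphenyl)-5,8-dihydroxy-6,7-dimethoxychromen-4-one, via potassium 8-sulfate ester 11 (not isolated)
Conditions: K2S2O8 (1.5 equiv), KOH (aq.), pyridine, 0 °C to rt; then HCl (aq., about 2 M), 85 °C, N2
Reagents that add atoms: potassium peroxodisulfate, [K+].[K+].[O-]S(=O)(=O)OOS(=O)(=O)[O-]
Why: Elbs persulfate oxidation, in which the 5-phenoxide attacks a peroxide oxygen of S2O8(2−) through its para carbon C8, the only free position of ring A; brief acid hydrolysis of the aryl sulfate then frees the 8-hydroxyl.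

Step 9
Reactants: 12 2-(2-benzyloxy-6-methoxyphenyl)-5,8-dihydroxy-6,7-dimethoxychromen-4-one
Product: 14 2-(2-benzyloxy-6-methoxyphenyl)-5,6-dihydroxy-7,8-dimethoxychromen-4-one, via open-chain 1,3-diketone 13 (not isolated)
Conditions: H2SO4 (3 M aq.)/1,4-dioxane 1:1, degassed, Ar, 100 °C, followed by HPLC until the isomer composition no longer changes
Reagents that add atoms: none
Why: Protonation of the C4 carbonyl makes C2 electrophilic, water adds there and the O1–C2 bond breaks to give diketone 13, whose ring A has free hydroxyls on both carbons ortho to the acyl group and can turn about the C4–C4a bond. Attack of the former 5-hydroxyl on the C2 carbonyl (6-exo-trig) and loss of water form the new O1–C2 bond and ring C, so the old 6- and 7-methoxyls become the 8- and 7-methoxyls and the old O1 and 8-hydroxyl become the 5- and 6-hydroxyls. This is the Wessely–Moser rearrangement, the known acid isomerisation of 5,8-dihydroxy- and 5,7,8-trioxygenated flavones to their 5,6- and 5,6,7-isomers. No stereocentre is formed. The selectivity needed is the choice between the two ortho hydroxyls, which is thermodynamic because both closures are reversible in hot acid; the 5,6-dihydroxy isomer is expected to prevail because it keeps the chelated 5-hydroxyl and adds a contiguous O6–H···O5–H···O4 hydrogen-bond chain. The benzyl ether keeps the ring-B oxygen out of the closure, and dilute H2SO4, whose counter-ion is a poor nucleophile, is chosen so that this ether should survive.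

Step 10
Reactants: 14 2-(2-benzyloxy-6-methoxyphenyl)-5,6-dihydroxy-7,8-dimethoxychromen-4-one
Product: 15 5,6,2'-trihydroxy-7,8,6'-trimethoxyflavone, that is 5,6-dihydroxy-2-(2-hydroxy-6-methoxyphenyl)-7,8-dimethoxychromen-4-one
Conditions: H2 (1 atm), 10% Pd/C, EtOAc/MeOH, rt
Reagents that add atoms: none
Why: Catalytic hydrogenolysis of the aryl benzyl ether; the methyl ethers, the catechol and the C2=C3 bond of the pyranone are not expected to react at 1 atm and room temperature.

**Compound list**

1 | 3,4,5-trimethoxyphenol | COc1cc(O)cc(OC)c1OC | starting material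
2 | difluoroboron chelate of 1-(6-hydroxy-2,3,4-trimethoxyphenyl)ethanone (2,2-difluoro-5,6,7-trimethoxy-4-methyl-1,3,2-benzodioxaborinine, zwitterionic O–B–O chelate) | CC1=[O+][B-](F)(F)Oc2cc(OC)c(OC)c(OC)c21 | intermediate
3 | 1-(6-hydroxy-2,3,4-trimethoxyphenyl)ethanone | CC(=O)c1c(O)cc(OC)c(OC)c1OC | intermediate
4 | 2-hydroxy-6-methoxybenzoic acid | COc1cccc(O)c1C(=O)O | starting material
5 | benzyl 2-(benzyloxy)-6-methoxybenzoate | COc1cccc(OCc2ccccc2)c1C(=O)OCc1ccccc1 | intermediate
6 | 2-(benzyloxy)-6-methoxybenzoic acid | COc1cccc(OCc2ccccc2)c1C(=O)O | intermediate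
7 | 2-(benzyloxy)-6-methoxybenzoyl chloride | COc1cccc(OCc2ccccc2)c1C(=O)Cl | intermediate
8 | 1-(2-benzyloxy-6-methoxyphenyl)-3-(6-hydroxy-2,3,4-trimethoxyphenyl)propane-1,3-dione (drawn as diketo form) | COc1cccc(OCc2ccccc2)c1C(=O)CC(=O)c1c(O)cc(OC)c(OC)c1OC | intermediate
9 | 2-(2-benzyloxy-6-methoxyphenyl)-5,6,7-trimethoxychromen-4-one | COc1cccc(OCc2ccccc2)c1-c1cc(=O)c2c(OC)c(OC)c(OC)cc2o1 | intermediate
10 | 2-(2-benzyloxy-6-methoxyphenyl)-5-hydroxy-6,7-dimethoxychromen-4-one | COc1cccc(OCc2ccccc2)c1-c1cc(=O)c2c(O)c(OC)c(OC)cc2o1 | intermediate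
11 | potassium 2-(2-benzyloxy-6-methoxyphenyl)-5-hydroxy-6,7-dimethoxy-4-oxochromen-8-yl sulfate | COc1cccc(OCc2ccccc2)c1-c1cc(=O)c2c(O)c(OC)c(OC)c(OS(=O)(=O)[O-])c2o1.[K+] | intermediate
12 | 2-(2-benzyloxy-6-methoxyphenyl)-5,8-dihydroxy-6,7-dimethoxychromen-4-one | COc1cccc(OCc2ccccc2)c1-c1cc(=O)c2c(O)c(OC)c(OC)c(O)c2o1 | intermediate
13 | 1-(2-benzyloxy-6-methoxyphenyl)-3-(2,3,6-trihydroxy-4,5-dimethoxyphenyl)propane-1,3-dione | COc1cccc(OCc2ccccc2)c1C(=O)CC(=O)c1c(O)c(O)c(OC)c(OC)c1O | intermediate
14 | 2-(2-benzyloxy-6-methoxyphenyl)-5,6-dihydroxy-7,8-dimethoxychromen-4-one | COc1cccc(OCc2ccccc2)c1-c1cc(=O)c2c(O)c(O)c(OC)c(OC)c2o1 | intermediate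
15 | 5,6,2'-trihydroxy-7,8,6'-trimethoxyflavone | COc1cccc(O)c1-c1cc(=O)c2c(O)c(O)c(OC)c(OC)c2o1 | target

**Step count**

Total: 10 steps. Longest linear sequence: 9 steps (from 4 through steps 2–10); the branch from 1 joins at step 5.

**Steps most likely to fail**

Step 9 (key isomerisation). The equilibrium may not lie far enough toward 14. Ring opening may be slow because C2 is shielded by the 2',6'-disubstituted ring B. The benzyl ether may be lost in hot acid, which would let ring B take part in the closure. The open diketone may also be cleaved by acid retro-Claisen hydrolysis. The fallback reaches the same ring-A pattern by chelation-relayed demethylation instead of isomerisation. It sets out from acid chloride 7, which is combined with the purchasable 1-(2-hydroxy-3,4,5,6-tetramethoxyphenyl)ethanone F1 under the LiN(SiMe3)2 conditions of step 5 to give 1-(2-benzyloxy-6-methoxyphenyl)-3-(2-hydroxy-3,4,5,6-tetramethoxyphenyl)propane-1,3-dione F2. Cyclodehydration with TsOH in toluene gives 2-(2-benzyloxy-6-methoxyphenyl)-5,6,7,8-tetramethoxychromen-4-one F3, and hydrogenolysis (H2, 10% Pd/C) gives 2-(2-hydroxy-6-methoxyphenyl)-5,6,7,8-tetramethoxychromen-4-one F4. Anhydrous AlBr3 in MeCN at 0 °C to rt should then cleave the 5-methoxyl through the C4 carbonyl chelate and the 6-methoxyl through the aluminium 5-phenoxide, leaving the 7-, 8- and 6'-methoxyls. The fallback comes back to the route at the target 15.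

Step 8 (Elbs oxidation). Conversion in persulfate oxidations of chelated 5-hydroxyflavones is usually modest. The hydroquinone formed may be oxidised further, and the chromone may be attacked by alkali on long standing. The fallback oxidises the same phenol to the para-quinone and reduces it. It sets out from 10, which PhI(OAc)2 in aqueous MeCN at 0 °C should convert into 2-(2-benzyloxy-6-methoxyphenyl)-6,7-dimethoxychromene-4,5,8-trione F5. Reduction with Na2S2O4 in EtOAc/water then gives the hydroquinone, and the fallback comes back at 12.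

Step 7 (5-O-demethylation). The Lewis acid may also cleave the benzyl ether, or the cleavage may run on to the 6-methoxyl through the newly formed magnesium 5-phenoxide. The fallback accepts loss of the benzyl group and puts it back selectively. It sets out from 9, which BCl3 in CH2Cl2 (−78 to 0 °C) should convert into 5-hydroxy-2-(2-hydroxy-6-methoxyphenyl)-6,7-dimethoxychromen-4-one F6 by cleaving both the chelated 5-methyl ether and the benzyl ether. BnBr and K2CO3 in acetone then benzylate only the 2'-hydroxyl, since the chelated 5-hydroxyl is unreactive, and the fallback comes back at 10.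

**Further compounds**

F1 | step 9 | 1-(2-hydroxy-3,4,5,6-tetramethoxyphenyl)ethanone | CC(=O)c1c(O)c(OC)c(OC)c(OC)c1OC
F2 | step 9 | 1-(2-benzyloxy-6-methoxyphenyl)-3-(2-hydroxy-3,4,5,6-tetramethoxyphenyl)propane-1,3-dione | COc1cccc(OCc2ccccc2)c1C(=O)CC(=O)c1c(O)c(OC)c(OC)c(OC)c1OC
F3 | step 9 | 2-(2-benzyloxy-6-methoxyphenyl)-5,6,7,8-tetramethoxychromen-4-one | COc1cccc(OCc2ccccc2)c1-c1cc(=O)c2c(OC)c(OC)c(OC)c(OC)c2o1
F4 | step 9 | 2-(2-hydroxy-6-methoxyphenyl)-5,6,7,8-tetramethoxychromen-4-one | COc1cccc(O)c1-c1cc(=O)c2c(OC)c(OC)c(OC)c(OC)c2o1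
F5 | step 8 | 2-(2-benzyloxy-6-methoxyphenyl)-6,7-dimethoxychromene-4,5,8-trione | COc1cccc(OCc2ccccc2)c1C1=CC(=O)C2=C(O1)C(=O)C(OC)=C(OC)C2=O
F6 | step 7 | 5-hydroxy-2-(2-hydroxy-6-methoxyphenyl)-6,7-dimethoxychromen-4-one | COc1cccc(O)c1-c1cc(=O)c2c(O)c(OC)c(OC)cc2o1
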